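The synthesis rests on disconnecting the O1–C6 bond of the 1,2-dioxane. C6 is a fully substituted carbon bonded to peroxide oxygen O1, and its ethyl group maps onto the CH2CH2O arm of a 2,2-disubstituted oxetane. In the key step the terminal oxygen of a C3 hydroperoxy acetal opens that oxetane at its tertiary carbon, which closes the six-membered peroxide ring and sets C6 by inversion in one operation. The precursor is an open chain carrying the C4 ethyl stereocentre, the (R)-oxetane at the future C6 with the complete side chain, and C3 as a methoxy hydroperoxy acetal; C3 is set last by axial addition to the cyclic peroxycarbenium ion.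

Key step: step 16

Remark: ring atoms are numbered O1–O2–C3–C4–C5–C6. The target is read as (3S,4S,6S) with a (4R,5E)-4-ethyloct-5-enyl chain, so the C3 acetate arm and the C4 and C6 ethyl groups are all cis. C3 of compounds 27–32 is carried as a mixture of epimers on purpose, because it is reset in the last step.

Step 1
Reactants: 1 (2E)-pent-2-enal
Product: 2 (3R,4E)-hept-4-en-3-ol
Conditions: Et2Zn (1.5 equiv), (+)-DAIB [(2R)-3-exo-(dimethylamino)isoborneol, 3 mol %], toluene, 0 °C; then 1 M aq. HCl
Reagents that add atoms: diethylzinc, CC[Zn]CC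
Why: Amino-alcohol-catalysed enantioselective addition of a dialkylzinc to an aldehyde gives 1,2-addition only, and the (+)-catalyst, mirror image of the (−)-form that gives (S)-carbinols, delivers ethyl to the carbonyl face that sets the (R)-carbinol centre.

Step 2
Reactants: 2 (3R,4E)-hept-4-en-3-ol; 3 triethyl orthoacetate
Product: 5 ethyl (3R,4E)-3-ethylhept-4-enoate, via ketene acetal 4 (not isolated)
Conditions: 3 (5 equiv), EtCO2H (5 mol %), 140 °C, EtOH distilled off
Reagents that add atoms: none
Why: Johnson–Claisen rearrangement, in which the mixed ketene acetal reacts through a chair transition state with the carbinol ethyl group equatorial, giving the E alkene and transferring the (R)-carbinol chirality suprafacially to the new C–C bond, which sets the (R)-configured side-chain stereocentre.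

Step 3
Reactants: 5 ethyl (3R,4E)-3-ethylhept-4-enoate
Product: 6 (3R,4E)-3-ethylhept-4-enal
Conditions: i-Bu2AlH (1.05 equiv), CH2Cl2, −78 °C; then aq. potassium sodium tartrate
Reagents that add atoms: none
Why: Partial reduction of an ester with one equivalent of i-Bu2AlH at −78 °C stops at the aluminium hemiacetal, which releases the aldehyde only on work-up, and the β-stereocentre cannot epimerise.

Step 4
Reactants: 6 (3R,4E)-3-ethylhept-4-enal
Product: 7 (4R,5E)-4-ethylocta-1,5-diene
Conditions: Ph3PCH3Br, KN(SiMe3)2, THF, 0 °C → rt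
Reagents that add atoms: methyltriphenylphosphonium bromide, C[P+](c1ccccc1)(c1ccccc1)c1ccccc1.[Br-]
Why: Wittig methylenation with the non-stabilised ylide converts the aldehyde into the terminal alkene without touching the stereocentre or the E alkene.

Step 5
Reactants: 8 (4R)-4-benzyl-1,3-oxazolidin-2-one; 9 butanoyl chloride
Product: 10 (4R)-4-benzyl-3-butanoyl-1,3-oxazolidin-2-one
Conditions: Et3N, DMAP (10 mol %), CH2Cl2, 0 °C → rt
Reagents that add atoms: none
Why: N-Acylation of the oxazolidinone by the acid chloride under amine base and nucleophilic catalysis is the standard loading of an Evans auxiliary.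

Step 6
Reactants: 10 (4R)-4-benzyl-3-butanoyl-1,3-oxazolidin-2-one; 11 propargyl bromide
Product: 13 (4R)-4-benzyl-3-[(2S)-2-ethylpent-4-ynoyl]-1,3-oxazolidin-2-one, via sodium Z-enolate 12 (not isolated)
Conditions: NaN(SiMe3)2, THF, −78 °C; then 11, −78 → −40 °C
Reagents that add atoms: none
Why: Evans asymmetric alkylation, in which the sodium-chelated Z-enolate is alkylated by the reactive propargylic bromide on the face opposite the benzyl group of the (R)-auxiliary, which sets the (S)-configured carbon that becomes C4.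

Step 7
Reactants: 13 (4R)-4-benzyl-3-[(2S)-2-ethylpent-4-ynoyl]-1,3-oxazolidin-2-one
Product: 14 (2S)-2-ethylpent-4-yn-1-ol
Conditions: LiBH4, H2O (1 equiv), Et2O, 0 °C
Reagents that add atoms: none
Why: Reductive cleavage of the imide with LiBH4 attacks the exocyclic carbonyl selectively, gives the primary alcohol without epimerisation of the adjacent stereocentre and returns the auxiliary.

Step 8
Reactants: 14 (2S)-2-ethylpent-4-yn-1-ol
Product: 16 (4S)-4-(dimethoxymethyl)hex-1-yne, via (2S)-2-ethylpent-4-ynal 15 (not isolated)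
Conditions: TEMPO (10 mol %), PhI(OAc)2, CH2Cl2, rt; then HC(OMe)3, MeOH, TsOH·H2O (2 mol %), 0 °C → rt
Reagents that add atoms: trimethyl orthoformate, COC(OC)OC
Why: Oxoammonium-mediated oxidation stops at the aldehyde without α-epimerisation, and acid-catalysed acetalisation driven by the orthoformate in the same flask converts the configurationally labile aldehyde at once into the dimethyl acetal that later supplies the C3 acetal carbon.

Step 9
Reactants: 16 (4S)-4-(dimethoxymethyl)hex-1-yne
Product: 18 (5S)-5-(dimethoxymethyl)hept-2-yn-1-ol, via lithium acetylide 17 (not isolated)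
Conditions: n-BuLi, THF, −78 °C; then (CH2O)n, −78 °C → rt
Reagents that add atoms: formaldehyde (as paraformaldehyde), C=O
Why: Deprotonation of the terminal alkyne and addition of the lithium acetylide to formaldehyde (alkynylation of an aldehyde) gives the propargylic alcohol, the acetal being inert to base.

Step 10
Reactants: 18 (5S)-5-(dimethoxymethyl)hept-2-yn-1-ol
Product: 20 (2Z,5S)-5-(dimethoxymethyl)-3-iodohept-2-en-1-ol, via cyclic vinylalanate 19 (not isolated)
Conditions: NaAlH2(OCH2CH2OMe)2, THF, 0 °C → rt; then I2, −78 → 0 °C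
Reagents that add atoms: iodine, II
Why: Hydroxyl-directed trans-hydroalumination of a propargylic alcohol delivers hydride to C2 and aluminium to C3 within a five-membered alkoxy-alanate, and iodinolysis of the C–Al bond with retention gives the Z vinyl iodide regio- and stereoselectively.

Step 11
Reactants: 7 (4R,5E)-4-ethylocta-1,5-diene; 20 (2Z,5S)-5-(dimethoxymethyl)-3-iodohept-2-en-1-ol
Product: 22 (2E,7R,8E)-3-[(2S)-2-(dimethoxymethyl)butyl]-7-ethylundeca-2,8-dien-1-ol, via B-alkyl-9-borabicyclononane 21 (not isolated)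
Conditions: 7, 9-BBN-H (1.1 equiv), THF, 0 °C → rt; then 20, PdCl2(dppf) (5 mol %), AsPh3 (5 mol %), Cs2CO3, DMF/H2O, rt
Reagents that add atoms: none
Why: 9-BBN-H hydroborates only the terminal alkene of 7 in the anti-Markovnikov sense, and the B-alkyl Suzuki–Miyaura coupling proceeds with retention of the vinyl iodide geometry, so the side chain ends up cis to the hydroxymethyl group (E by priority).

Step 12
Reactants: 22 (2E,7R,8E)-3-[(2S)-2-(dimethoxymethyl)butyl]-7-ethylundeca-2,8-dien-1-ol
Product: 23 [(2R,3R)-3-[(2S)-2-(dimethoxymethyl)butyl]-3-[(4R,5E)-4-ethyloct-5-en-1-yl]oxiran-2-yl]methanol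
Conditions: Ti(Oi-Pr)4 (10 mol %), D-(−)-diethyl tartrate (12 mol %), t-BuOOH, 4 Å molecular sieves, CH2Cl2, −20 °C
Reagents that add atoms: tert-butyl hydroperoxide, CC(C)(C)OO
Why: Sharpless asymmetric epoxidation is directed by the allylic hydroxyl, leaves the isolated alkene untouched, and with D-(−)-tartrate delivers oxygen to the face of this 3,3-disubstituted E allylic alcohol that gives the (2R,3R)-epoxide (mirror image of the geraniol/L-(+)-tartrate case), which sets the tertiary C–O stereocentre that becomes the oxetane carbon.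

Step 13
Reactants: 23 [(2R,3R)-3-[(2S)-2-(dimethoxymethyl)butyl]-3-[(4R,5E)-4-ethyloct-5-en-1-yl]oxiran-2-yl]methanol
Product: 24 (3R,7R,8E)-3-[(2S)-2-(dimethoxymethyl)butyl]-7-ethylundec-8-ene-1,3-diol
Conditions: NaAlH2(OCH2CH2OMe)2, THF, 0 °C
Reagents that add atoms: none
Why: Regioselective reductive opening of a 2,3-epoxy alcohol, in which the aluminium alkoxide delivers hydride to C2, the less substituted epoxide carbon, gives the 1,3-diol with the tertiary carbinol configuration untouched.

Step 14
Reactants: 24 (3R,7R,8E)-3-[(2S)-2-(dimethoxymethyl)butyl]-7-ethylundec-8-ene-1,3-diol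
Product: 26 (2R)-2-[(2S)-2-(dimethoxymethyl)butyl]-2-[(4R,5E)-4-ethyloct-5-en-1-yl]oxetane, via primary tosylate 25 (not isolated)
Conditions: n-BuLi (1.0 equiv), THF, 0 °C; TsCl (1.0 equiv); then KOt-Bu (1.1 equiv), 0 °C → rt
Reagents that add atoms: none
Why: Selective sulfonylation of the primary alkoxide followed by intramolecular Williamson etherification (4-exo-tet attack of the tertiary alkoxide on the primary tosylate) forms the oxetane without breaking a bond at the stereocentre, so its configuration is retained.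

Step 15
Reactants: 26 (2R)-2-[(2S)-2-(dimethoxymethyl)butyl]-2-[(4R,5E)-4-ethyloct-5-en-1-yl]oxetane
Product: 27 (1RS,2S)-2-ethyl-1-methoxy-3-{(2R)-2-[(4R,5E)-4-ethyloct-5-en-1-yl]oxetan-2-yl}propyl hydroperoxide
Conditions: anhydrous H2O2 in Et2O (10 equiv), camphorsulfonic acid (5 mol %), 0 °C; then solid NaHCO3
Reagents that add atoms: hydrogen peroxide, OO
Why: Acid-catalysed acetal exchange, in which the oxocarbenium ion from the dimethyl acetal is captured by the large excess of hydrogen peroxide to give the 1-methoxyalkyl hydroperoxide, should stop at mono-exchange because the hydroperoxy acetal ionises less readily, and the weak sulfonic acid at 0 °C is expected to activate the acetal faster than the oxetane; C3 forms as a mixture of epimers.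

Step 16
Reactants: 27 (1RS,2S)-2-ethyl-1-methoxy-3-{(2R)-2-[(4R,5E)-4-ethyloct-5-en-1-yl]oxetan-2-yl}propyl hydroperoxide
Product: 29 2-[(3RS,4S,6S)-4-ethyl-6-[(4R,5E)-4-ethyloct-5-en-1-yl]-3-methoxy-1,2-dioxan-6-yl]ethan-1-ol, via trimethylsilyl ether 28 (not isolated)
Conditions: Me3SiOTf (1.2 equiv), 2,6-di-tert-butyl-4-methylpyridine (1.5 equiv), CH2Cl2, −78 → −40 °C; then aq. citric acid, THF, 0 °C
Reagents that add atoms: none
Why: Me3SiOTf silylates the oxetane oxygen, the most Lewis-basic site, and the terminal oxygen of the C3 hydroperoxide attacks the tertiary carbon C6 from the side opposite the breaking C–O bond while the hindered pyridine takes up the proton, so that O1–C6 forms as the oxetane opens and the released oxygen stays on the two-carbon arm as its silyl ether, cleaved on work-up. The closest known reaction type is the Lewis acid-promoted opening of 2,2-disubstituted oxetanes at the tertiary carbon by hydrogen peroxide and alkyl hydroperoxides with predominant inversion, of which this is the tethered version. The 1,2-dioxane closes in the 6-exo-tet mode, the leaving oxygen lying outside the new ring. The configuration of C6 is controlled by the oxetane stereocentre installed in step 12, backside attack turning (R) in 27 into (S) in 29. The step needs the peroxide oxygen to reach C6 faster than C6 ionises to a free cation and faster than the acetal methoxy oxygen can attack in a 5-exo mode or the acetal itself ionises; the tethered α-effect nucleophile five atoms away, the inductively deactivated acetal oxygens, the proton-free medium and the low temperature are expected to secure this.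

Step 17
Reactants: 29 2-[(3RS,4S,6S)-4-ethyl-6-[(4R,5E)-4-ethyloct-5-en-1-yl]-3-methoxy-1,2-dioxan-6-yl]ethan-1-ol
Product: 30 2-[(3RS,4S,6S)-4-ethyl-6-[(4R,5E)-4-ethyloct-5-en-1-yl]-3-methoxy-1,2-dioxan-6-yl]ethyl 4-methylbenzenesulfonate
Conditions: TsCl, pyridine, CH2Cl2, 0 °C
Reagents that add atoms: p-toluenesulfonyl chloride, Cc1ccc(cc1)S(=O)(=O)Cl
Why: Sulfonylation of the primary alcohol with TsCl and pyridine is a standard activation that the dialkyl peroxide and the peroxy acetal tolerate.

Step 18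
Reactants: 30 2-[(3RS,4S,6S)-4-ethyl-6-[(4R,5E)-4-ethyloct-5-en-1-yl]-3-methoxy-1,2-dioxan-6-yl]ethyl 4-methylbenzenesulfonate
Product: 32 (3RS,4S,6S)-4,6-diethyl-6-[(4R,5E)-4-ethyloct-5-en-1-yl]-3-methoxy-1,2-dioxane, via primary iodide 31 (not isolated)
Conditions: NaI, DMSO, 40 °C; then NaBH4, rt
Reagents that add atoms: none
Why: Finkelstein exchange followed by SN2 hydride displacement of the primary iodide by NaBH4 in a dipolar aprotic solvent gives the ethyl group at room temperature, conditions under which dialkyl peroxides and peroxy acetals should not be reduced and no radicals are formed.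

Step 19
Reactants: 32 (3RS,4S,6S)-4,6-diethyl-6-[(4R,5E)-4-ethyloct-5-en-1-yl]-3-methoxy-1,2-dioxane
Product: 33 methyl 2-[(3S,4S,6S)-4,6-diethyl-6-[(4R,5E)-4-ethyloct-5-en-1-yl]-1,2-dioxan-3-yl]acetate
Conditions: 1-(tert-butyldimethylsilyloxy)-1-methoxyethene (3 equiv), TiCl4 (1.1 equiv), CH2Cl2, −78 °C
Reagents that add atoms: 1-(tert-butyldimethylsilyloxy)-1-methoxyethene, C=C(OC)O[Si](C)(C)C(C)(C)C
Why: Mukaiyama-type substitution of a cyclic peroxy acetal, in which TiCl4 removes the exocyclic methoxy group from either C3 epimer and the silyl ketene acetal adds axially to the peroxycarbenium half-chair that keeps the C4 ethyl pseudoequatorial (the flipped form would place it 1,3-diaxial to a C6 substituent), anti to the pseudoaxial C4–H, so the acetate arm should end up axial and cis to the C4 ethyl, which sets (3S).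

Compound list
1 | (2E)-pent-2-enal | CC/C=C/C=O | starting material
2 | (3R,4E)-hept-4-en-3-ol | CC/C=C/[C@H](O)CC | intermediate
3 | triethyl orthoacetate | CCOC(C)(OCC)OCC | starting material
4 | 1-ethoxy-1-[(3R,4E)-hept-4-en-3-yloxy]ethene (ketene acetal) | CC/C=C/[C@@H](CC)OC(=C)OCC | intermediate
5 | ethyl (3R,4E)-3-ethylhept-4-enoate | CC/C=C/[C@H](CC)CC(=O)OCC | intermediate
6 | (3R,4E)-3-ethylhept-4-enal | CC/C=C/[C@H](CC)CC=O | intermediate
7 | (4R,5E)-4-ethylocta-1,5-diene | CC/C=C/[C@H](CC)CC=C | intermediate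
8 | (4R)-4-benzyl-1,3-oxazolidin-2-one | O=C1OC[C@@H](Cc2ccccc2)N1 | starting material
9 | butanoyl chloride | CCCC(=O)Cl | starting material
10 | (4R)-4-benzyl-3-butanoyl-1,3-oxazolidin-2-one | CCCC(=O)N1C(=O)OC[C@H]1Cc1ccccc1 | intermediate
11 | propargyl bromide (3-bromoprop-1-yne) | C#CCBr | starting material
12 | sodium (1Z)-1-[(4R)-4-benzyl-2-oxo-1,3-oxazolidin-3-yl]but-1-en-1-olate | CC/C=C(\[O-])N1C(=O)OC[C@H]1Cc1ccccc1.[Na+] | intermediate
13 | (4R)-4-benzyl-3-[(2S)-2-ethylpent-4-ynoyl]-1,3-oxazolidin-2-one | C#CC[C@H](CC)C(=O)N1C(=O)OC[C@H]1Cc1ccccc1 | intermediate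
14 | (2S)-2-ethylpent-4-yn-1-ol | C#CC[C@H](CC)CO | intermediate
15 | (2S)-2-ethylpent-4-ynal | C#CC[C@H](CC)C=O | intermediate
16 | (4S)-4-(dimethoxymethyl)hex-1-yne | C#CC[C@H](CC)C(OC)OC | intermediate
17 | [(4S)-4-(dimethoxymethyl)hex-1-yn-1-yl]lithium | [Li]C#CC[C@H](CC)C(OC)OC | intermediate
18 | (5S)-5-(dimethoxymethyl)hept-2-yn-1-ol | OCC#CC[C@H](CC)C(OC)OC | intermediate
19 | sodium 3-[(2S)-2-(dimethoxymethyl)butyl]-2,2-bis(2-methoxyethoxy)-2,5-dihydro-1,2-oxaluminol-2-uide (cyclic vinylalanate) | COCCO[Al-]1(OCCOC)OCC=C1C[C@H](CC)C(OC)OC.[Na+] | intermediate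
20 | (2Z,5S)-5-(dimethoxymethyl)-3-iodohept-2-en-1-ol | OC/C=C(\I)C[C@H](CC)C(OC)OC | intermediate
21 | 9-[(4R,5E)-4-ethyloct-5-en-1-yl]-9-borabicyclo[3.3.1]nonane | CC/C=C/[C@H](CC)CCCB1C2CCCC1CCC2 | intermediate
22 | (2E,7R,8E)-3-[(2S)-2-(dimethoxymethyl)butyl]-7-ethylundeca-2,8-dien-1-ol | CC/C=C/[C@H](CC)CCC/C(=C\CO)C[C@H](CC)C(OC)OC | intermediate
23 | [(2R,3R)-3-[(2S)-2-(dimethoxymethyl)butyl]-3-[(4R,5E)-4-ethyloct-5-en-1-yl]oxiran-2-yl]methanol | CC/C=C/[C@H](CC)CCC[C@@]1(O[C@@H]1CO)C[C@H](CC)C(OC)OC | intermediate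
24 | (3R,7R,8E)-3-[(2S)-2-(dimethoxymethyl)butyl]-7-ethylundec-8-ene-1,3-diol | CC/C=C/[C@H](CC)CCC[C@](O)(CCO)C[C@H](CC)C(OC)OC | intermediate
25 | (3R,7R,8E)-3-[(2S)-2-(dimethoxymethyl)butyl]-7-ethyl-3-hydroxyundec-8-en-1-yl 4-methylbenzenesulfonate | CC/C=C/[C@H](CC)CCC[C@](O)(CCOS(=O)(=O)c1ccc(C)cc1)C[C@H](CC)C(OC)OC | intermediate
26 | (2R)-2-[(2S)-2-(dimethoxymethyl)butyl]-2-[(4R,5E)-4-ethyloct-5-en-1-yl]oxetane | CC/C=C/[C@H](CC)CCC[C@]1(CCO1)C[C@H](CC)C(OC)OC | intermediate
27 | (1RS,2S)-2-ethyl-1-methoxy-3-{(2R)-2-[(4R,5E)-4-ethyloct-5-en-1-yl]oxetan-2-yl}propyl hydroperoxide | CC/C=C/[C@H](CC)CCC[C@]1(CCO1)C[C@H](CC)C(OC)OO | intermediate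
28 | {2-[(3RS,4S,6S)-4-ethyl-6-[(4R,5E)-4-ethyloct-5-en-1-yl]-3-methoxy-1,2-dioxan-6-yl]ethoxy}trimethylsilane | CC/C=C/[C@H](CC)CCC[C@@]1(CCO[Si](C)(C)C)C[C@H](CC)C(OC)OO1 | intermediate
29 | 2-[(3RS,4S,6S)-4-ethyl-6-[(4R,5E)-4-ethyloct-5-en-1-yl]-3-methoxy-1,2-dioxan-6-yl]ethan-1-ol | CC/C=C/[C@H](CC)CCC[C@@]1(CCO)C[C@H](CC)C(OC)OO1 | intermediate
30 | 2-[(3RS,4S,6S)-4-ethyl-6-[(4R,5E)-4-ethyloct-5-en-1-yl]-3-methoxy-1,2-dioxan-6-yl]ethyl 4-methylbenzenesulfonate | CC/C=C/[C@H](CC)CCC[C@@]1(CCOS(=O)(=O)c2ccc(C)cc2)C[C@H](CC)C(OC)OO1 | intermediate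
31 | (3RS,4S,6S)-4-ethyl-6-[(4R,5E)-4-ethyloct-5-en-1-yl]-6-(2-iodoethyl)-3-methoxy-1,2-dioxane | CC/C=C/[C@H](CC)CCC[C@@]1(CCI)C[C@H](CC)C(OC)OO1 | intermediate
32 | (3RS,4S,6S)-4,6-diethyl-6-[(4R,5E)-4-ethyloct-5-en-1-yl]-3-methoxy-1,2-dioxane | CC/C=C/[C@H](CC)CCC[C@@]1(CC)C[C@H](CC)C(OC)OO1 | intermediate
33 | methyl 2-[(3S,4S,6S)-4,6-diethyl-6-[(4R,5E)-4-ethyloct-5-en-1-yl]-1,2-dioxan-3-yl]acetate | CC/C=C/[C@H](CC)CCC[C@@]1(CC)C[C@H](CC)[C@H](CC(=O)OC)OO1 | target

Total step count: 19. Longest linear sequence: 15 steps (steps 5–19, from 8 and 9 to 33); the side-chain branch (steps 1–4) joins in step 11.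

Steps most likely to fail

Step 16. The silylated oxetane may ionise to a free tertiary cation before the peroxide oxygen arrives, which would erode the invertive course at C6 and open elimination pathways. The acetal methoxy oxygen may also engage C6 in a five-membered mode. The fallback reverses the order of the two C–O bond formations and sets out from 26. The oxetane is opened intermolecularly at the tertiary carbon with ethereal H2O2 and catalytic Me3SiOTf in Et2O at −78 → 0 °C, the bimolecular reaction known to run with predominant inversion, where the large excess of H2O2 should outcompete internal oxygen nucleophiles. This should give (3S,7R,8E)-3-[(2S)-2-(dimethoxymethyl)butyl]-7-ethyl-3-hydroperoxyundec-8-en-1-ol F1. Catalytic camphorsulfonic acid in CH2Cl2 then closes the ring from the other end by intramolecular peroxyacetalisation (O2–C3, loss of methanol), and the route is rejoined at 29.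

Step 15. The acid needed for acetal exchange may open the oxetane (attack by H2O2 or by an acetal oxygen), and exchange may run on to the geminal bis-hydroperoxide. The fallback uses no acid while the oxetane is present and sets out from 26. Catalytic iodine in wet acetone at rt removes the dimethyl acetal under neutral conditions to give (2S)-2-ethyl-3-{(2R)-2-[(4R,5E)-4-ethyloct-5-en-1-yl]oxetan-2-yl}propanal F2. Ethereal H2O2 adds to the aldehyde without catalyst to give the perhydrate (2S)-2-ethyl-3-{(2R)-2-[(4R,5E)-4-ethyloct-5-en-1-yl]oxetan-2-yl}-1-hydroperoxypropan-1-ol F3. Catalytic Me3SiOTf in Et2O at −78 °C then closes the ring in the same 6-exo mode to the peroxy hemiacetal (4S,6S)-4-ethyl-6-[(4R,5E)-4-ethyloct-5-en-1-yl]-6-(2-hydroxyethyl)-1,2-dioxan-3-ol F4. With no oxetane left, MeOH and pyridinium p-toluenesulfonate convert F4 into the methyl peroxy acetal, rejoining the route at 29.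

Step 19. Facial selectivity may be poor, because the very nucleophilic ketene acetal reacts with the peroxycarbenium ion through an early transition state and may add to both faces; the Lewis acid may also ionise the ring O2–C3 bond instead of the methoxy group. The fallback sets out from 32 and uses a weaker, smaller π-nucleophile, for which the stereoelectronic preference for axial attack should be expressed more fully. Trimethyl(vinyloxy)silane and TiCl4 in CH2Cl2 at −78 °C should give 2-[(3S,4S,6S)-4,6-diethyl-6-[(4R,5E)-4-ethyloct-5-en-1-yl]-1,2-dioxan-3-yl]acetaldehyde F5. Pinnick oxidation (NaClO2, NaH2PO4, 2-methylbut-2-ene, t-BuOH/H2O) gives 2-[(3S,4S,6S)-4,6-diethyl-6-[(4R,5E)-4-ethyloct-5-en-1-yl]-1,2-dioxan-3-yl]acetic acid F6. Me3SiCHN2 in MeOH/toluene then gives the methyl ester, arriving at 33.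

Further compounds
F1 | step 16 | (3S,7R,8E)-3-[(2S)-2-(dimethoxymethyl)butyl]-7-ethyl-3-hydroperoxyundec-8-en-1-ol | CC/C=C/[C@H](CC)CCC[C@@](OO)(CCO)C[C@H](CC)C(OC)OC
F2 | step 15 | (2S)-2-ethyl-3-{(2R)-2-[(4R,5E)-4-ethyloct-5-en-1-yl]oxetan-2-yl}propanal | CC/C=C/[C@H](CC)CCC[C@]1(CCO1)C[C@H](CC)C=O
F3 | step 15 | (2S)-2-ethyl-3-{(2R)-2-[(4R,5E)-4-ethyloct-5-en-1-yl]oxetan-2-yl}-1-hydroperoxypropan-1-ol | CC/C=C/[C@H](CC)CCC[C@]1(CCO1)C[C@H](CC)C(O)OO
F4 | step 15 | (4S,6S)-4-ethyl-6-[(4R,5E)-4-ethyloct-5-en-1-yl]-6-(2-hydroxyethyl)-1,2-dioxan-3-ol | CC/C=C/[C@H](CC)CCC[C@@]1(CCO)C[C@H](CC)C(O)OO1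
F5 | step 19 | 2-[(3S,4S,6S)-4,6-diethyl-6-[(4R,5E)-4-ethyloct-5-en-1-yl]-1,2-dioxan-3-yl]acetaldehyde | CC/C=C/[C@H](CC)CCC[C@@]1(CC)C[C@H](CC)[C@H](CC=O)OO1
F6 | step 19 | 2-[(3S,4S,6S)-4,6-diethyl-6-[(4R,5E)-4-ethyloct-5-en-1-yl]-1,2-dioxan-3-yl]acetic acid | CC/C=C/[C@H](CC)CCC[C@@]1(CC)C[C@H](CC)[C@H](CC(=O)O)OO1
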